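**Assumption:** the target has no stereocentre (it is achiral), so no stereocontrol is needed; the two sulfated compounds are drawn as free acids but handled as disodium salts until a final H+ exchange.

## Retrosynthetic overview

1. Target ⇐ hydrogenolysis of three benzyl ethers ⇐ double O-sulfation ⇐ bis-phenol ⇐ removal of two MOM groups from a fully protected diaryl ether (Bn on the oxygens that stay free, MOM on the two that get sulfated).
2. Diaryl ether C–O bond ⇐ Ullmann coupling of 2,6-bis(benzyloxy)-4-(methoxymethoxy)phenol (ring B) with 1-(benzyloxy)-3-bromo-5-(methoxymethoxy)benzene (ring A).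
3. Ring B phenol ⇐ 2,6-bis(benzyloxy)hydroquinone ⇐ quinone ⇐ 3,5-bis(benzyloxy)phenol ⇐ phloroglucinol.
4. The phloroglucinol ring is the only ring formed and is formed first. It carries every C–C bond made in the synthesis: intermolecular Claisen condensation of diethyl acetonedicarboxylate with diethyl malonate, Dieckmann closure, aromatisation, decarboxylation.
5. Ring A is bought intact as 3,5-dibromophenol, desymmetrised by Br→OH exchange, and joined last.

## Route

**Step 1**
Reactants: 1 diethyl 3-oxopentanedioate (diethyl acetonedicarboxylate); 2 diethyl malonate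
Product: 5 diethyl 2,4,6-trihydroxybenzene-1,3-dicarboxylate, via acyclic Claisen triester 3 (not isolated), via cyclohexanetrione diester 4 (not isolated)
Conditions: NaOEt (2.2 equiv), EtOH, rt; strip EtOH, neat melt 140–145 °C, 1 h; cold 2 M HCl
Reagents that add atoms: none
Why: Crossed Claisen condensation – the enolate of 1 C-acylates an ester of 2 to give 3, the second α-carbon closes the ring by Dieckmann condensation to 4, and irreversible enolisation to the aromatic phloroglucinol diester (as its sodium salt) drives the equilibria; no stereocentre is formed.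

**Step 2**
Reactants: 5 diethyl 2,4,6-trihydroxybenzene-1,3-dicarboxylate
Product: 8 phloroglucinol, via 2,4,6-trihydroxybenzene-1,3-dicarboxylic acid 6 (not isolated), via 2,4,6-trihydroxybenzoic acid 7 (not isolated)
Conditions: 10% aq KOH, reflux, N2, 3 h; conc. HCl to pH 1, 80 °C until CO2 evolution stops
Reagents that add atoms: none
Why: Ester saponification followed by the very easy ipso-protonation/decarboxylation of 2,4,6-trihydroxybenzoic acids (β-keto-acid-like keto tautomers).

**Step 3**
Reactants: 8 phloroglucinol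
Product: 9 benzene-1,3,5-triyl triacetate
Conditions: Ac2O (4 equiv), pyridine, DMAP (cat.), 0 °C → rt
Reagents that add atoms: acetic anhydride, CC(=O)OC(C)=O
Why: Exhaustive O-acetylation (nucleophilic acyl substitution) masks all three phenols so they can be unveiled one at a time in step 4.

**Step 4**
Reactants: 9 benzene-1,3,5-triyl triacetate
Product: 11 3,5-bis(benzyloxy)phenyl acetate, via 5-(benzyloxy)-1,3-phenylene diacetate 10 (not isolated)
Conditions: NaH (4.4 equiv), BnCl (2.1 equiv), DMF, 0 °C; H2O (2.0 equiv) added dropwise over 2 h; AcOH quench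
Reagents that add atoms: benzyl chloride, ClCc1ccccc1
Why: One-pot deacetylation/Williamson etherification – NaOH generated slowly from NaH and the measured water cleaves one aryl acetate at a time and each phenoxide is O-benzylated at once, which avoids the C-benzylation of free phloroglucinol and stops at the dibenzyl ether monoacetate.

**Step 5**
Reactants: 11 3,5-bis(benzyloxy)phenyl acetate
Product: 12 3,5-bis(benzyloxy)phenol
Conditions: K2CO3 (0.2 equiv), MeOH–THF, rt, 1 h
Reagents that add atoms: none
Why: Base-catalysed transesterification (Zemplén-type methanolysis) of the aryl acetate; benzyl ethers are inert.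

**Step 6**
Reactants: 12 3,5-bis(benzyloxy)phenol
Product: 13 2,6-bis(benzyloxy)-1,4-benzoquinone
Conditions: Fremy's salt (2.5 equiv), aq KH2PO4, acetone–H2O, 0 °C → rt
Reagents that add atoms: potassium nitrosodisulfonate (Fremy's salt), [K+].[K+].[O]N(S(=O)(=O)[O-])S(=O)(=O)[O-]
Why: Teuber oxidation – the phenoxyl radical is trapped through oxygen at the free para position (between the two benzyloxy groups), so only the 2,6-dialkoxy-1,4-quinone can form.

**Step 7**
Reactants: 13 2,6-bis(benzyloxy)-1,4-benzoquinone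
Product: 14 2,6-bis(benzyloxy)benzene-1,4-diol
Conditions: Na2S2O4 (3 equiv), THF–H2O, rt, Ar; crude used directly
Reagents that add atoms: none
Why: Dithionite reduction of the quinone to the hydroquinone; benzyl ethers are untouched.

**Step 8**
Reactants: 14 2,6-bis(benzyloxy)benzene-1,4-diol
Product: 15 2,6-bis(benzyloxy)-4-(methoxymethoxy)phenol
Conditions: MOMCl (1.05 equiv), iPr2NEt (1.2 equiv), CH2Cl2, −20 → 0 °C, Ar
Reagents that add atoms: chloromethyl methyl ether, COCCl
Why: Regioselective O-alkylation (MOM acetal formation) – the 4-OH is more acidic (two meta alkoxy groups) and unhindered, whereas the 1-OH is flanked by two benzyloxy groups.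

**Step 9**
Reactants: 16 3,5-dibromophenol
Product: 17 1-(benzyloxy)-3,5-dibromobenzene
Conditions: BnBr (1.1 equiv), K2CO3 (1.5 equiv), DMF, rt
Reagents that add atoms: benzyl bromide, BrCc1ccccc1
Why: Williamson ether synthesis on a phenoxide.

**Step 10**
Reactants: 17 1-(benzyloxy)-3,5-dibromobenzene
Product: 20 3-(benzyloxy)-5-bromophenol, via aryllithium 18 (not isolated), via dimethyl arylboronate 19 (not isolated)
Conditions: n-BuLi (1.05 equiv), Et2O, −78 °C; B(OMe)3 (1.5 equiv), −78 °C → rt; AcOH, 30% H2O2, 0 °C → rt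
Reagents that add atoms: hydrogen peroxide, OO (phenol oxygen of 20); n-butyllithium, [Li]CCCC (lithium of 18 only); trimethyl borate, COB(OC)OC (B(OMe)2 of 19 only)
Why: Bromine–lithium exchange (only one Br exchanges, since the aryl anion deactivates the second), borylation and boronate oxidation turn one C–Br into C–OH, desymmetrising the ring without a statistical step.

**Step 11**
Reactants: 20 3-(benzyloxy)-5-bromophenol
Product: 21 1-(benzyloxy)-3-bromo-5-(methoxymethoxy)benzene
Conditions: MOMCl (1.3 equiv), iPr2NEt (1.6 equiv), CH2Cl2, 0 °C → rt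
Reagents that add atoms: chloromethyl methyl ether, COCCl
Why: Standard MOM protection (O-alkylation) of the single free phenol.

**Step 12**
Reactants: 15 2,6-bis(benzyloxy)-4-(methoxymethoxy)phenol; 21 1-(benzyloxy)-3-bromo-5-(methoxymethoxy)benzene (1.2 equiv)
Product: 22 1,3-bis(benzyloxy)-2-[3-(benzyloxy)-5-(methoxymethoxy)phenoxy]-5-(methoxymethoxy)benzene
Conditions: CuI (10 mol %), picolinic acid (20 mol %), K3PO4 (2 equiv), DMSO, 90 °C, Ar, 24 h
Reagents that add atoms: none
Why: Ullmann-type Cu(I)-catalysed C–O coupling with a picolinic acid ligand, conditions suited to di-ortho-substituted phenols and electron-rich aryl bromides; MOM and benzyl ethers are base-stable.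

**Step 13**
Reactants: 22 the protected diaryl ether
Product: 23 3-(benzyloxy)-5-[2,6-bis(benzyloxy)-4-hydroxyphenoxy]phenol
Conditions: conc. HCl (cat.), MeOH–THF (3:1), 45 °C
Reagents that add atoms: none
Why: Acid-catalysed acetal cleavage (transacetalisation of both MOM groups to methanol); benzyl and diaryl ethers survive dilute HCl.

**Step 14**
Reactants: 23 3-(benzyloxy)-5-[2,6-bis(benzyloxy)-4-hydroxyphenoxy]phenol
Product: 24 3-(benzyloxy)-5-[2,6-bis(benzyloxy)-4-(sulfooxy)phenoxy]phenyl hydrogen sulfate
Conditions: SO3·pyridine (8 equiv), pyridine, 50 °C, 12 h; aq NaHCO3, reversed-phase chromatography (disodium salt)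
Reagents that add atoms: sulfur trioxide–pyridine complex, O=S(=O)([O-])[n+]1ccccc1
Why: O-sulfonation of the two free, unhindered phenols; the benzylated oxygens cannot react, so the sulfation pattern is fixed by the protecting-group pattern.

**Step 15**
Reactants: 24 the tribenzyl bis-sulfate (disodium salt)
Product: 25 3-[2,6-dihydroxy-4-(sulfooxy)phenoxy]-5-hydroxyphenyl hydrogen sulfate (target)
Conditions: H2 (1 atm), 10% Pd/C, MeOH–H2O, rt; filter; Dowex 50W (H+), 0 °C; lyophilise (store as disodium salt if kept)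
Reagents that add atoms: none
Why: Catalytic hydrogenolysis of the three aryl benzyl ethers; aryl sulfate monoester salts are stable to H2/Pd in neutral medium, and the target has no stereocentre to set or scramble.

## Compound list

1 | diethyl 3-oxopentanedioate | CCOC(=O)CC(=O)CC(=O)OCC | starting material
2 | diethyl malonate | CCOC(=O)CC(=O)OCC | starting material
3 | diethyl 4-(ethoxycarbonyl)-3,5-dioxoheptanedioate | CCOC(=O)CC(=O)C(C(=O)OCC)C(=O)CC(=O)OCC | intermediate (not isolated)
4 | diethyl 2,4,6-trioxocyclohexane-1,3-dicarboxylate | CCOC(=O)C1C(=O)CC(=O)C(C(=O)OCC)C1=O | intermediate (not isolated)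
5 | diethyl 2,4,6-trihydroxybenzene-1,3-dicarboxylate | CCOC(=O)c1c(O)cc(O)c(C(=O)OCC)c1O | intermediate
6 | 2,4,6-trihydroxybenzene-1,3-dicarboxylic acid | OC(=O)c1c(O)cc(O)c(C(=O)O)c1O | intermediate (not isolated)
7 | 2,4,6-trihydroxybenzoic acid | OC(=O)c1c(O)cc(O)cc1O | intermediate (not isolated)
8 | phloroglucinol (benzene-1,3,5-triol) | Oc1cc(O)cc(O)c1 | intermediate
9 | benzene-1,3,5-triyl triacetate | CC(=O)Oc1cc(OC(C)=O)cc(OC(C)=O)c1 | intermediate
10 | 5-(benzyloxy)-1,3-phenylene diacetate | CC(=O)Oc1cc(OCc2ccccc2)cc(OC(C)=O)c1 | intermediate (not isolated)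
11 | 3,5-bis(benzyloxy)phenyl acetate | CC(=O)Oc1cc(OCc2ccccc2)cc(OCc2ccccc2)c1 | intermediate
12 | 3,5-bis(benzyloxy)phenol | Oc1cc(OCc2ccccc2)cc(OCc2ccccc2)c1 | intermediate
13 | 2,6-bis(benzyloxy)cyclohexa-2,5-diene-1,4-dione | O=C1C=C(OCc2ccccc2)C(=O)C(OCc2ccccc2)=C1 | intermediate
14 | 2,6-bis(benzyloxy)benzene-1,4-diol | Oc1cc(OCc2ccccc2)c(O)c(OCc2ccccc2)c1 | intermediate
15 | 2,6-bis(benzyloxy)-4-(methoxymethoxy)phenol | COCOc1cc(OCc2ccccc2)c(O)c(OCc2ccccc2)c1 | intermediate
16 | 3,5-dibromophenol | Oc1cc(Br)cc(Br)c1 | starting material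
17 | 1-(benzyloxy)-3,5-dibromobenzene | Brc1cc(Br)cc(OCc2ccccc2)c1 | intermediate
18 | [3-(benzyloxy)-5-bromophenyl]lithium | [Li]c1cc(Br)cc(OCc2ccccc2)c1 | intermediate (not isolated)
19 | dimethyl [3-(benzyloxy)-5-bromophenyl]boronate | COB(OC)c1cc(Br)cc(OCc2ccccc2)c1 | intermediate (not isolated)
20 | 3-(benzyloxy)-5-bromophenol | Oc1cc(Br)cc(OCc2ccccc2)c1 | intermediate
21 | 1-(benzyloxy)-3-bromo-5-(methoxymethoxy)benzene | COCOc1cc(Br)cc(OCc2ccccc2)c1 | intermediate
22 | 1,3-bis(benzyloxy)-2-[3-(benzyloxy)-5-(methoxymethoxy)phenoxy]-5-(methoxymethoxy)benzene | COCOc1cc(OCc2ccccc2)cc(Oc2c(OCc3ccccc3)cc(OCOC)cc2OCc2ccccc2)c1 | intermediate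
23 | 3-(benzyloxy)-5-[2,6-bis(benzyloxy)-4-hydroxyphenoxy]phenol | Oc1cc(OCc2ccccc2)cc(Oc2c(OCc3ccccc3)cc(O)cc2OCc2ccccc2)c1 | intermediate
24 | 3-(benzyloxy)-5-[2,6-bis(benzyloxy)-4-(sulfooxy)phenoxy]phenyl hydrogen sulfate | O=S(=O)(O)Oc1cc(OCc2ccccc2)cc(Oc2c(OCc3ccccc3)cc(OS(=O)(=O)O)cc2OCc2ccccc2)c1 | intermediate
25 | 3-[2,6-dihydroxy-4-(sulfooxy)phenoxy]-5-hydroxyphenyl hydrogen sulfate | O=S(=O)(O)Oc1cc(O)cc(Oc2c(O)cc(OS(=O)(=O)O)cc2O)c1 | target

## Summary

Total step count: 15. Longest linear sequence: 12 steps (steps 1–8, then 12–15); the ring A branch is steps 9–11.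

Three steps most likely to fail, with fallbacks:

**Step 12 (Ullmann coupling; the riskiest step).** The phenol is di-ortho-substituted and easily oxidised. The fallback sets out from 21 and comes back at 22. Bromine–lithium exchange (n-BuLi, THF, −78 °C) gives [3-(benzyloxy)-5-(methoxymethoxy)phenyl]lithium F6. Quenching with B(OiPr)3 and aq NH4Cl work-up gives [3-(benzyloxy)-5-(methoxymethoxy)phenyl]boronic acid F7. F7 is joined to phenol 15 by an oxidative Chan–Lam–Evans coupling (Cu(OAc)2, pyridine, 4 Å sieves, CH2Cl2, dry air, rt), a method that tolerates 2,6-disubstituted phenols, to give 22.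

**Step 8 (regioselective mono-MOM protection of an air-sensitive hydroquinone).** The fallback sets out from 12 and comes back at 15, bypassing 13 and 14. Vilsmeier–Haack formylation (POCl3, DMF, 0 °C → rt; aq NaOAc) para to the OH gives 2,6-bis(benzyloxy)-4-hydroxybenzaldehyde F3, separated from the less polar, hydrogen-bonded ortho isomer. MOMCl/iPr2NEt then gives 2,6-bis(benzyloxy)-4-(methoxymethoxy)benzaldehyde F4, in which the MOM position is unambiguous. Baeyer–Villiger (Dakin-type) oxidation with mCPBA (CH2Cl2, NaHCO3) gives 2,6-bis(benzyloxy)-4-(methoxymethoxy)phenyl formate F5, and methanolysis (K2CO3, MeOH) gives 15.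

**Step 1 (crossed Claisen/Dieckmann).** Self-condensation of 1 can compete. The fallback sets out from 2 alone and comes back at 8. Heating sodio-diethyl malonate neat at 140–150 °C trimerises three molecules of 2 through successive Claisen condensations to triethyl 2,4,6-trihydroxybenzene-1,3,5-tricarboxylate F1, with no cross-selectivity problem. Saponification (aq KOH, reflux) gives 2,4,6-trihydroxybenzene-1,3,5-tricarboxylic acid F2, which on acidification and warming decarboxylates through 6 and 7 to phloroglucinol 8.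

## Further compounds

F1 | step 1 | triethyl 2,4,6-trihydroxybenzene-1,3,5-tricarboxylate | CCOC(=O)c1c(O)c(C(=O)OCC)c(O)c(C(=O)OCC)c1O
F2 | step 1 | 2,4,6-trihydroxybenzene-1,3,5-tricarboxylic acid | OC(=O)c1c(O)c(C(=O)O)c(O)c(C(=O)O)c1O
F3 | step 8 | 2,6-bis(benzyloxy)-4-hydroxybenzaldehyde | O=Cc1c(OCc2ccccc2)cc(O)cc1OCc1ccccc1
F4 | step 8 | 2,6-bis(benzyloxy)-4-(methoxymethoxy)benzaldehyde | COCOc1cc(OCc2ccccc2)c(C=O)c(OCc2ccccc2)c1
F5 | step 8 | 2,6-bis(benzyloxy)-4-(methoxymethoxy)phenyl formate | COCOc1cc(OCc2ccccc2)c(OC=O)c(OCc2ccccc2)c1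
F6 | step 12 | [3-(benzyloxy)-5-(methoxymethoxy)phenyl]lithium | [Li]c1cc(OCOC)cc(OCc2ccccc2)c1
F7 | step 12 | [3-(benzyloxy)-5-(methoxymethoxy)phenyl]boronic acid | COCOc1cc(OCc2ccccc2)cc(B(O)O)c1
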